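Ring A (C1'–C6' with its exocyclic C6'=C7' bond) is treated as the electrocyclic valence isomer of an acyclic (Z)-dienylallene. In the key step a Wittig reaction of a prenyl ylide with a 2-methylallenal creates C3'=C4', and the resulting tetraene closes thermally (6π) from the gem-dimethyl carbon C1' onto the central allene carbon C6'. Ring, ring diene and exocyclic retro double bond thus arise in one operation from two acyclic three-carbon units. Ring B comes from ketoisophorone by asymmetric transfer hydrogenation and Meyer–Schuster rearrangement. The two C14 retro-aldehydes are then joined through a symmetrical C12 bis-phosphonium salt by two successive Wittig reactions.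

Key step: step 4

Remark: carotenoid numbering is used (ring A = C1'–C6', the dienylidene ring; ring B = C1–C6, the hydroxylated ring), and because protonation of the ring-A triene at C7' would trigger a 1,2-methyl shift to an arene, every step after step 4 is kept neutral or basic.

Step 1
Reactants: 1 3,3-diethoxyprop-1-yne; 2 [(tert-butyldimethylsilyl)oxy]acetaldehyde
Product: 5 1-[(tert-butyldimethylsilyl)oxy]-5,5-diethoxypent-3-yn-2-yl methanesulfonate (racemic), via lithium acetylide 3 (not isolated), via lithium alkoxide 4 (not isolated)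
Conditions: n-BuLi, THF, −78 °C; add 2, −78 °C; then MsCl, −78 to 0 °C
Reagents that add atoms: methanesulfonyl chloride, CS(=O)(=O)Cl
Why: Acetylide addition to an aldehyde followed by in situ O-sulfonylation of the lithium alkoxide should give the propargylic mesylate, whose racemic carbinol centre is immaterial because it becomes an allene axis that is destroyed in step 4.

Step 2
Reactants: 5
Product: 6 tert-butyl[(5,5-diethoxy-4-methylpenta-2,3-dien-1-yl)oxy]dimethylsilane (racemic allene)
Conditions: MeMgBr (1.5 equiv), CuBr·SMe2 (10 mol%), LiBr, THF, −78 to −20 °C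
Reagents that add atoms: methylmagnesium bromide, C[Mg]Br
Why: Copper-catalysed anti-SN2' substitution of a propargylic mesylate by a Grignard reagent should deliver the methyl group to the distal alkyne carbon and give the trisubstituted allene, the mesylate being a far better leaving group than the acetal ethoxy groups.

Step 3
Reactants: 6
Product: 7 5-[(tert-butyldimethylsilyl)oxy]-2-methylpenta-2,3-dienal (racemic; used at once)
Conditions: oxalic acid (10% aq.) on silica gel, CH2Cl2, 0 °C to rt
Reagents that add atoms: water, O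
Why: Mild acid-catalysed acetal hydrolysis on wet silica should unmask the aldehyde without cleaving the primary silyl ether or isomerising the allene to a conjugated dienal.

Step 4
Reactants: 7; 8 (3-methylbut-2-en-1-yl)triphenylphosphonium bromide
Product: 11 tert-butyldimethyl{[(2E)-2-(2,6,6-trimethylcyclohexa-2,4-dien-1-ylidene)ethyl]oxy}silane, via prenyl ylide 9 (not isolated), via Z-tetraene 10 (not isolated)
Conditions: 8, KN(SiMe3)2, THF, −78 to 0 °C; add 7, −78 °C to rt; then 65 °C, argon, dark
Reagents that add atoms: none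
Why: Deprotonation of 8 gives the semi-stabilised allyl ylide 9, which under lithium-free conditions should add through its unhindered α-carbon (the γ-carbon is blocked by the gem-dimethyl group) to the formyl group of allenal 7 and collapse through the oxaphosphetane to the (5Z)-tetraene 10, creating the C3'=C4' bond (Wittig olefination). On warming, 10 should undergo a thermally allowed disrotatory 6π-electrocyclisation in which the isopropylidene terminus C1' bonds to the central allene carbon C6'; this closes ring A, turns C3'=C4' into the central single bond of the ring diene and leaves the distal allene π-bond as the exocyclic C6'=C7' bond. The closest known reaction types are the tandem Wittig/6π sequence and the facile electrocyclisation of (Z)-1,2,4,6-heptatetraenes to 5-alkylidenecyclohexa-1,3-dienes; ring A closes in the hexatriene-to-cyclohexadiene mode onto an sp carbon, which lowers the barrier, and the closure is irreversible because the gem-dimethyl carbon blocks aromatisation and hydrogen shifts. No sp3 stereocentre is created (C1' carries two methyl groups and the racemic allene axis is destroyed); the only stereo element, the C6'=C7' geometry, is set by torquoselection, the larger CH2OTBS group rotating away from the incoming gem-dimethyl terminus to give the 2E isomer, which is corrected by equilibration in step 6. The step needs cis geometry at C3'=C4' (only the Z-triene can cyclise; the lithium-free conditions should give a useful share of it and the unreactive trans-tetraene is separable from 11) and 1,2- rather than conjugate addition to the allenal, which the low temperature and the high electrophilicity of the formyl group should secure.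

Step 5
Reactants: 11
Product: 12 (2E)-2-(2,6,6-trimethylcyclohexa-2,4-dien-1-ylidene)ethan-1-ol
Conditions: Bu4NF, THF, 0 °C
Reagents that add atoms: none
Why: Fluoride-mediated desilylation is chosen because it is non-acidic and should leave the cross-conjugated ring-A triene untouched.

Step 6
Reactants: 12
Product: 14 (2Z)-2-(2,6,6-trimethylcyclohexa-2,4-dien-1-ylidene)acetaldehyde, via E-trienal 13 (not isolated)
Conditions: MnO2 (activated, excess), CH2Cl2, rt; filter; then I2 (2 mol%), K2CO3, daylight, rt
Reagents that add atoms: none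
Why: Chemoselective MnO2 oxidation of the allylic alcohol gives trienal 13, and iodine-catalysed equilibration about C6'=C7' should favour 14, whose formyl group lies beside the gem-dimethyl carbon C1' and avoids allylic 1,3-strain with the in-plane C5' methyl group (the geometry of natural retro-carotenoids), so that either geometry from step 4 converges here.

Step 7
Reactants: 14; 15 2-(triphenylphosphoranylidene)propanal
Product: 16 (2E,4Z)-2-methyl-4-(2,6,6-trimethylcyclohexa-2,4-dien-1-ylidene)but-2-enal
Conditions: toluene, 80 °C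
Reagents that add atoms: none
Why: Wittig olefination with a formyl-stabilised α-methyl ylide should be E-selective for the new trisubstituted C8'=C9' bond and stop after one homologation because the α-branched product enal is less electrophilic.

Step 8
Reactants: 17 ketoisophorone (2,6,6-trimethylcyclohex-2-ene-1,4-dione)
Product: 18 (4S)-4-hydroxy-2,6,6-trimethylcyclohex-2-en-1-one
Conditions: RuCl(p-cymene)[(S,S)-TsDPEN] (1 mol%), HCO2H/Et3N (5:2), CH2Cl2, rt
Reagents that add atoms: none
Why: Noyori asymmetric transfer hydrogenation should reduce only the less hindered C4 carbonyl (C1 is flanked by the quaternary carbon and the methylated alkene carbon), and the (S,S)-ligand is expected, by analogy with aryl and alkenyl ketones, to deliver hydride to the face that gives the 4S alcohol.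

Step 9
Reactants: 18
Product: 19 (4S)-4-[(tert-butyldimethylsilyl)oxy]-2,6,6-trimethylcyclohex-2-en-1-one
Conditions: TBSCl, imidazole, DMF, rt
Reagents that add atoms: tert-butyldimethylsilyl chloride, CC(C)(C)[Si](C)(C)Cl
Why: Standard silylation of the secondary alcohol protects the allylic hydroxyl against the Grignard reagent and the rearrangement catalyst without touching the stereocentre.

Step 10
Reactants: 19
Product: 20 (4S)-4-[(tert-butyldimethylsilyl)oxy]-1-ethynyl-2,6,6-trimethylcyclohex-2-en-1-ol (C1 epimer mixture)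
Conditions: ethynylmagnesium bromide, THF, 0 °C to rt; aq. NH4Cl
Reagents that add atoms: ethynylmagnesium bromide, C#C[Mg]Br
Why: 1,2-Addition of the small alkynyl Grignard reagent to the hindered, non-enolisable ketone should give the tertiary carbinol, whose new centre forms as an epimer mixture that is immaterial because it becomes sp2 in step 11.

Step 11
Reactants: 20
Product: 22 (2E)-2-[(4S)-4-[(tert-butyldimethylsilyl)oxy]-2,6,6-trimethylcyclohex-2-en-1-ylidene]acetaldehyde, via Z-dienal 21 (not isolated)
Conditions: MoO2(acac)2 (2 mol%), AuCl(PPh3) (2 mol%), AgOTf (2 mol%), toluene, rt; then I2 (2 mol%), K2CO3, daylight, rt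
Reagents that add atoms: none
Why: Meyer–Schuster rearrangement (1,3-hydroxyl shift and tautomerisation; Rupe dehydration is excluded because neither neighbouring ring carbon carries hydrogen) should give the dienal as a mixture about the new C6=C7 bond, and iodine-catalysed equilibration should favour the 2E isomer with the formyl group beside the gem-dimethyl carbon and away from the in-plane C5 methyl group.

Step 12
Reactants: 22; 15 2-(triphenylphosphoranylidene)propanal
Product: 23 (2E,4E)-4-[(4S)-4-[(tert-butyldimethylsilyl)oxy]-2,6,6-trimethylcyclohex-2-en-1-ylidene]-2-methylbut-2-enal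
Conditions: toluene, 80 °C
Reagents that add atoms: none
Why: Wittig olefination with the formyl-stabilised α-methyl ylide should form the trisubstituted C8=C9 bond E-selectively, as in step 7.

Step 13
Reactants: 24 1,4-dioxane-2,3-diol; 25 ethyl (2E)-4-(diethoxyphosphoryl)-3-methylbut-2-enoate
Product: 29 diethyl (2E,4E,6E,8E)-3,8-dimethyldeca-2,4,6,8-tetraenedioate, via sodium phosphonate 26 (not isolated), via glyoxal 27 (not isolated), via mono-olefination aldehyde 28 (not isolated)
Conditions: 25 (2.2 equiv), NaH (4.4 equiv), THF, 0 °C; add 24, 0 °C to rt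
Reagents that add atoms: none
Why: Twofold Horner–Wadsworth–Emmons olefination of glyoxal, released in the flask from its dioxanediol form, should be E-selective for the two new disubstituted double bonds while the methyl-bearing double bonds equilibrate through the delocalised phosphonate anion to the E form, the symmetrical all-E diester being purified by crystallisation.

Step 14
Reactants: 29
Product: 30 (2E,4E,6E,8E)-3,8-dimethyldeca-2,4,6,8-tetraene-1,10-diol
Conditions: i-Bu2AlH (4.5 equiv), CH2Cl2, −78 to 0 °C; aq. potassium sodium tartrate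
Reagents that add atoms: none
Why: Low-temperature 1,2-reduction of the conjugated diester with the aluminium hydride should give the bis-allylic diol without touching the tetraene.

Step 15
Reactants: 30
Product: 31 [(2E,4E,6E,8E)-3,8-dimethyldeca-2,4,6,8-tetraene-1,10-diyl]bis(triphenylphosphonium) dibromide
Conditions: PPh3·HBr (2.1 equiv), MeOH/CH2Cl2, rt
Reagents that add atoms: triphenylphosphine hydrobromide, Br.c1ccc(cc1)P(c1ccccc1)c1ccccc1
Why: Acid-mediated allylic substitution through the delocalised polyenyl cation, the usual way to carotenoid Wittig salts, should place phosphorus at the primary termini under thermodynamic control and keep the all-E tetraene.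

Step 16
Reactants: 31; 23
Product: 33 triphenyl{(2E,4E,6E,8E,10E,12E,14E)-14-[(4S)-4-[(tert-butyldimethylsilyl)oxy]-2,6,6-trimethylcyclohex-2-en-1-ylidene]-3,8,12-trimethyltetradeca-2,4,6,8,10,12-hexaen-1-yl}phosphonium bromide (C26 salt; drawn 10E in carotenoid numbering), via mono-ylide 32 (not isolated)
Conditions: 31 (3 equiv), NaOMe (1 equiv based on 23), CH2Cl2/MeOH, 0 °C; add 23, rt; excess 31 recovered
Reagents that add atoms: none
Why: Wittig olefination of the mono-ylide, generated with one equivalent of base in excess bis-salt to suppress double olefination, should form the C10=C11 bond, and any 10Z isomer is carried on and converges in the thermal isomerisation of step 17.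

Step 17
Reactants: 33; 16
Product: 35 tert-butyl{[(1S,4E)-3,5,5-trimethyl-4-[(2E,4E,6E,8E,10E,12E,14E,16E,18Z)-3,7,12,16-tetramethyl-18-(2,6,6-trimethylcyclohexa-2,4-dien-1-ylidene)octadeca-2,4,6,8,10,12,14,16-octaen-1-ylidene]cyclohex-2-en-1-yl]oxy}dimethylsilane (silyl ether of the target), via polyenyl ylide 34 (not isolated)
Conditions: NaOMe, CH2Cl2/MeOH, 0 °C to rt; then n-heptane, 90 °C, N2, dark
Reagents that add atoms: none
Why: The second Wittig olefination forms the C10'=C11' bond and completes the C40 skeleton, and heating in heptane should isomerise the sterically hindered 10-cis and 10'-cis bonds (next to the C9 and C9' methyl groups) to the all-trans polyene, as is routine for Wittig-derived carotenoids, while the ring–chain double bonds stay in their preferred geometry.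

Step 18
Reactants: 35
Product: 36 CNP0202479.1, (1S,4E)-3,5,5-trimethyl-4-[(2E,4E,6E,8E,10E,12E,14E,16E,18Z)-3,7,12,16-tetramethyl-18-(2,6,6-trimethylcyclohexa-2,4-dien-1-ylidene)octadeca-2,4,6,8,10,12,14,16-octaen-1-ylidene]cyclohex-2-en-1-ol
Conditions: Bu4NF, THF, 0 °C to rt; neutral work-up, crystallisation
Reagents that add atoms: none
Why: Fluoride desilylation under non-acidic conditions should free the allylic 3-hydroxyl group without ionising it or protonating ring A, and the stereocentre set in step 8 is untouched.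

Compound list
1 | 3,3-diethoxyprop-1-yne (propargyl aldehyde diethyl acetal) | C#CC(OCC)OCC | starting material
2 | [(tert-butyldimethylsilyl)oxy]acetaldehyde | O=CCO[Si](C)(C)C(C)(C)C | starting material
3 | lithium 3,3-diethoxyprop-1-yn-1-ide (not isolated) | [Li]C#CC(OCC)OCC | intermediate
4 | lithium 1-[(tert-butyldimethylsilyl)oxy]-5,5-diethoxypent-3-yn-2-olate (racemic; not isolated) | CCOC(OCC)C#CC(O[Li])CO[Si](C)(C)C(C)(C)C | intermediate
5 | 1-[(tert-butyldimethylsilyl)oxy]-5,5-diethoxypent-3-yn-2-yl methanesulfonate (racemic) | CCOC(OCC)C#CC(OS(C)(=O)=O)CO[Si](C)(C)C(C)(C)C | intermediate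
6 | tert-butyl[(5,5-diethoxy-4-methylpenta-2,3-dien-1-yl)oxy]dimethylsilane (racemic allene) | CCOC(OCC)C(C)=C=CCO[Si](C)(C)C(C)(C)C | intermediate
7 | 5-[(tert-butyldimethylsilyl)oxy]-2-methylpenta-2,3-dienal (racemic allene) | O=CC(C)=C=CCO[Si](C)(C)C(C)(C)C | intermediate
8 | (3-methylbut-2-en-1-yl)triphenylphosphonium bromide | CC(C)=CC[P+](c1ccccc1)(c1ccccc1)c1ccccc1.[Br-] | starting material
9 | (3-methylbut-2-en-1-ylidene)triphenylphosphorane (not isolated) | CC(C)=CC=P(c1ccccc1)(c1ccccc1)c1ccccc1 | intermediate
10 | tert-butyl{[(5Z)-4,8-dimethylnona-2,3,5,7-tetraen-1-yl]oxy}dimethylsilane (racemic allene; not isolated) | CC(C)=C/C=C\C(C)=C=CCO[Si](C)(C)C(C)(C)C | intermediate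
11 | tert-butyldimethyl{[(2E)-2-(2,6,6-trimethylcyclohexa-2,4-dien-1-ylidene)ethyl]oxy}silane | CC1=CC=CC(C)(C)/C1=C/CO[Si](C)(C)C(C)(C)C | intermediate
12 | (2E)-2-(2,6,6-trimethylcyclohexa-2,4-dien-1-ylidene)ethan-1-ol | CC1=CC=CC(C)(C)/C1=C/CO | intermediate
13 | (2E)-2-(2,6,6-trimethylcyclohexa-2,4-dien-1-ylidene)acetaldehyde (not isolated) | CC1=CC=CC(C)(C)/C1=C/C=O | intermediate
14 | (2Z)-2-(2,6,6-trimethylcyclohexa-2,4-dien-1-ylidene)acetaldehyde (formyl group beside the gem-dimethyl carbon) | CC1=CC=CC(C)(C)\C1=C/C=O | intermediate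
15 | 2-(triphenylphosphoranylidene)propanal | CC(C=O)=P(c1ccccc1)(c1ccccc1)c1ccccc1 | starting material
16 | (2E,4Z)-2-methyl-4-(2,6,6-trimethylcyclohexa-2,4-dien-1-ylidene)but-2-enal (ring-A C14 aldehyde) | CC1=CC=CC(C)(C)\C1=C/C=C(C)/C=O | intermediate
17 | ketoisophorone (2,6,6-trimethylcyclohex-2-ene-1,4-dione) | CC1=CC(=O)CC(C)(C)C1=O | starting material
18 | (4S)-4-hydroxy-2,6,6-trimethylcyclohex-2-en-1-one | O=C1C(C)=C[C@@H](O)CC1(C)C | intermediate
19 | (4S)-4-[(tert-butyldimethylsilyl)oxy]-2,6,6-trimethylcyclohex-2-en-1-one | O=C1C(C)=C[C@@H](O[Si](C)(C)C(C)(C)C)CC1(C)C | intermediate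
20 | (4S)-4-[(tert-butyldimethylsilyl)oxy]-1-ethynyl-2,6,6-trimethylcyclohex-2-en-1-ol (C1 epimer mixture) | C#CC1(O)C(C)=C[C@@H](O[Si](C)(C)C(C)(C)C)CC1(C)C | intermediate
21 | (2Z)-2-[(4S)-4-[(tert-butyldimethylsilyl)oxy]-2,6,6-trimethylcyclohex-2-en-1-ylidene]acetaldehyde (not isolated) | O=C/C=C1\C(C)=C[C@@H](O[Si](C)(C)C(C)(C)C)CC1(C)C | intermediate
22 | (2E)-2-[(4S)-4-[(tert-butyldimethylsilyl)oxy]-2,6,6-trimethylcyclohex-2-en-1-ylidene]acetaldehyde | O=C/C=C1/C(C)=C[C@@H](O[Si](C)(C)C(C)(C)C)CC1(C)C | intermediate
23 | (2E,4E)-4-[(4S)-4-[(tert-butyldimethylsilyl)oxy]-2,6,6-trimethylcyclohex-2-en-1-ylidene]-2-methylbut-2-enal (ring-B C14 aldehyde) | O=C/C(C)=C/C=C1/C(C)=C[C@@H](O[Si](C)(C)C(C)(C)C)CC1(C)C | intermediate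
24 | 1,4-dioxane-2,3-diol (glyoxal equivalent) | OC1OCCOC1O | starting material
25 | ethyl (2E)-4-(diethoxyphosphoryl)-3-methylbut-2-enoate (commercial as an E/Z mixture; drawn E) | CCOC(=O)/C=C(\C)CP(=O)(OCC)OCC | starting material
26 | sodium salt of the phosphonate carbanion of 25 (not isolated) | CCOC(=O)/C=C(\C)[CH-]P(=O)(OCC)OCC.[Na+] | intermediate
27 | glyoxal (not isolated) | O=CC=O | intermediate
28 | ethyl (2E,4E)-3-methyl-6-oxohexa-2,4-dienoate (not isolated) | CCOC(=O)/C=C(C)/C=C/C=O | intermediate
29 | diethyl (2E,4E,6E,8E)-3,8-dimethyldeca-2,4,6,8-tetraenedioate | CCOC(=O)/C=C(C)/C=C/C=C/C(C)=C/C(=O)OCC | intermediate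
30 | (2E,4E,6E,8E)-3,8-dimethyldeca-2,4,6,8-tetraene-1,10-diol | OC/C=C(C)/C=C/C=C/C(C)=C/CO | intermediate
31 | [(2E,4E,6E,8E)-3,8-dimethyldeca-2,4,6,8-tetraene-1,10-diyl]bis(triphenylphosphonium) dibromide | [Br-].[Br-].c1ccccc1[P+](c1ccccc1)(c1ccccc1)C/C=C(C)/C=C/C=C/C(C)=C/C[P+](c1ccccc1)(c1ccccc1)c1ccccc1 | intermediate
32 | mono-ylide of 31 (not isolated) | [Br-].c1ccccc1P(c1ccccc1)(c1ccccc1)=C/C=C(C)/C=C/C=C/C(C)=C/C[P+](c1ccccc1)(c1ccccc1)c1ccccc1 | intermediate
33 | triphenyl{(2E,4E,6E,8E,10E,12E,14E)-14-[(4S)-4-[(tert-butyldimethylsilyl)oxy]-2,6,6-trimethylcyclohex-2-en-1-ylidene]-3,8,12-trimethyltetradeca-2,4,6,8,10,12-hexaen-1-yl}phosphonium bromide (C26 salt) | [Br-].c1ccccc1[P+](c1ccccc1)(c1ccccc1)C/C=C(C)/C=C/C=C/C(C)=C/C=C/C(C)=C/C=C1/C(C)=C[C@@H](O[Si](C)(C)C(C)(C)C)CC1(C)C | intermediate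
34 | ylide of 33 (not isolated) | c1ccccc1P(c1ccccc1)(c1ccccc1)=C/C=C(C)/C=C/C=C/C(C)=C/C=C/C(C)=C/C=C1/C(C)=C[C@@H](O[Si](C)(C)C(C)(C)C)CC1(C)C | intermediate
35 | tert-butyldimethylsilyl ether of the target at the 3-hydroxyl group (3S; all-trans chain; ring–chain geometry as in 36) | CC1=CC=CC(C)(C)\C1=C/C=C(C)/C=C/C=C(C)/C=C/C=C/C(C)=C/C=C/C(C)=C/C=C1/C(C)=C[C@@H](O[Si](C)(C)C(C)(C)C)CC1(C)C | intermediate
36 | CNP0202479.1, (1S,4E)-3,5,5-trimethyl-4-[(2E,4E,6E,8E,10E,12E,14E,16E,18Z)-3,7,12,16-tetramethyl-18-(2,6,6-trimethylcyclohexa-2,4-dien-1-ylidene)octadeca-2,4,6,8,10,12,14,16-octaen-1-ylidene]cyclohex-2-en-1-ol | CC1=CC=CC(C)(C)\C1=C/C=C(C)/C=C/C=C(C)/C=C/C=C/C(C)=C/C=C/C(C)=C/C=C1/C(C)=C[C@@H](O)CC1(C)C | target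

Total step count: 18. Longest linear sequence: 9 steps (steps 1–7, then 17 and 18).

Steps most likely to fail

Step 4. The olefination may deliver mainly the trans-tetraene, which cannot electrocyclise, or the ylide may add to the allene in conjugate fashion, so that little ring closure occurs. The fallback sets out from 7 and returns at 11. Stork–Zhao olefination of 7 with (iodomethyl)triphenylphosphonium iodide and NaN(SiMe3)2 (THF, DMPU, −78 °C) should give the cis-vinyl iodide tert-butyl{[(5Z)-6-iodo-4-methylhexa-2,3,5-trien-1-yl]oxy}dimethylsilane F1. Suzuki coupling of F1 with commercial 2-methylprop-1-en-1-ylboronic acid pinacol ester (Pd(PPh3)4, aq. K3PO4, THF, rt) should then give the geometrically defined tetraene 10, which on warming to 65 °C closes to 11.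

Step 11. Rearrangement of the hindered terminal ethynyl carbinol may stall, or ionisation of the tertiary alcohol may be followed by loss of the silyloxy group and formation of a ring triene. The fallback sets out from 19 and returns at 22. Addition of lithium ethoxyacetylide (ethoxyacetylene, n-BuLi, THF, −78 °C) to 19 should give the ynol ether carbinol (4S)-4-[(tert-butyldimethylsilyl)oxy]-1-(ethoxyethynyl)-2,6,6-trimethylcyclohex-2-en-1-ol F2. This rearranges far more readily (Sc(OTf)3 cat., EtOH/CH2Cl2, rt) to the ester ethyl (2E)-2-[(4S)-4-[(tert-butyldimethylsilyl)oxy]-2,6,6-trimethylcyclohex-2-en-1-ylidene]acetate F3. Reduction with i-Bu2AlH gives the allylic alcohol (2E)-2-[(4S)-4-[(tert-butyldimethylsilyl)oxy]-2,6,6-trimethylcyclohex-2-en-1-ylidene]ethan-1-ol F4, and MnO2 oxidation (with iodine equilibration if needed) gives 22.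

Step 16. Ylide formation on the symmetrical bis-salt may not stay at the mono stage (double olefination, transylidation), and the product salt may be hard to separate from the excess bis-salt. The fallback sets out from 30 and 23 and returns at 33. Partial oxidation of diol 30 with MnO2 should give the neutral, chromatographable hydroxy aldehyde (2E,4E,6E,8E)-10-hydroxy-3,8-dimethyldeca-2,4,6,8-tetraenal F5, with unreacted 30 recycled. Aldehyde 23 is reduced with NaBH4 to the allylic alcohol (2E,4E)-4-[(4S)-4-[(tert-butyldimethylsilyl)oxy]-2,6,6-trimethylcyclohex-2-en-1-ylidene]-2-methylbut-2-en-1-ol F6 and converted with PPh3·HBr into the C14 salt {(2E,4E)-4-[(4S)-4-[(tert-butyldimethylsilyl)oxy]-2,6,6-trimethylcyclohex-2-en-1-ylidene]-2-methylbut-2-en-1-yl}triphenylphosphonium bromide F7. Wittig reaction of F7 with F5 (NaOMe, CH2Cl2/MeOH) should give the C26 alcohol (2E,4E,6E,8E,10E,12E,14E)-14-[(4S)-4-[(tert-butyldimethylsilyl)oxy]-2,6,6-trimethylcyclohex-2-en-1-ylidene]-3,8,12-trimethyltetradeca-2,4,6,8,10,12-hexaen-1-ol F8, and PPh3·HBr converts F8 into 33.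

Further compounds
F1 | step 4 | tert-butyl{[(5Z)-6-iodo-4-methylhexa-2,3,5-trien-1-yl]oxy}dimethylsilane | I/C=C\C(C)=C=CCO[Si](C)(C)C(C)(C)C
F2 | step 11 | (4S)-4-[(tert-butyldimethylsilyl)oxy]-1-(ethoxyethynyl)-2,6,6-trimethylcyclohex-2-en-1-ol (C1 epimer mixture) | CCOC#CC1(O)C(C)=C[C@@H](O[Si](C)(C)C(C)(C)C)CC1(C)C
F3 | step 11 | ethyl (2E)-2-[(4S)-4-[(tert-butyldimethylsilyl)oxy]-2,6,6-trimethylcyclohex-2-en-1-ylidene]acetate | CCOC(=O)/C=C1/C(C)=C[C@@H](O[Si](C)(C)C(C)(C)C)CC1(C)C
F4 | step 11 | (2E)-2-[(4S)-4-[(tert-butyldimethylsilyl)oxy]-2,6,6-trimethylcyclohex-2-en-1-ylidene]ethan-1-ol | OC/C=C1/C(C)=C[C@@H](O[Si](C)(C)C(C)(C)C)CC1(C)C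
F5 | step 16 | (2E,4E,6E,8E)-10-hydroxy-3,8-dimethyldeca-2,4,6,8-tetraenal | O=C/C=C(C)/C=C/C=C/C(C)=C/CO
F6 | step 16 | (2E,4E)-4-[(4S)-4-[(tert-butyldimethylsilyl)oxy]-2,6,6-trimethylcyclohex-2-en-1-ylidene]-2-methylbut-2-en-1-ol | OC/C(C)=C/C=C1/C(C)=C[C@@H](O[Si](C)(C)C(C)(C)C)CC1(C)C
F7 | step 16 | {(2E,4E)-4-[(4S)-4-[(tert-butyldimethylsilyl)oxy]-2,6,6-trimethylcyclohex-2-en-1-ylidene]-2-methylbut-2-en-1-yl}triphenylphosphonium bromide | [Br-].c1ccccc1[P+](c1ccccc1)(c1ccccc1)C/C(C)=C/C=C1/C(C)=C[C@@H](O[Si](C)(C)C(C)(C)C)CC1(C)C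
F8 | step 16 | (2E,4E,6E,8E,10E,12E,14E)-14-[(4S)-4-[(tert-butyldimethylsilyl)oxy]-2,6,6-trimethylcyclohex-2-en-1-ylidene]-3,8,12-trimethyltetradeca-2,4,6,8,10,12-hexaen-1-ol | OC/C=C(C)/C=C/C=C/C(C)=C/C=C/C(C)=C/C=C1/C(C)=C[C@@H](O[Si](C)(C)C(C)(C)C)CC1(C)C
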